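## Retrosynthetic overview

1. Lepadin H ⇒ N‑Boc/5′‑O‑TBS decahydroquinolin‑3‑ol + (2E,4E)‑octa‑2,4‑dienoic acid (late C3–O acylation, then global acidolysis).
2. C5 side chain ⇒ Wittig olefination of a cis‑fused N‑Boc‑5‑oxodecahydroquinoline with a (5R)‑5‑silyloxyoctyl ylide, then convex‑face hydrogenation (sets C5, frees C3–OH).
3. Piperidine ring (formed second) ⇒ 6‑endo intramolecular aza‑Michael addition of a primary amine onto a 2‑alkylcyclohex‑2‑enone (sets C8a; C4a is then fixed under the N‑Boc group).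
4. Carbocycle (formed first) ⇒ intramolecular aldol condensation of a 1,5‑keto aldehyde released by ozonolysis of a 1‑alkylcyclopentene.
5. Acyclic precursor ⇒ Boc‑L‑alanine Weinreb amide + homoallylic Grignard, then anti‑selective ketone reduction (C2 from alanine, C3 by reduction); side chain from (R)‑epichlorohydrin.

Assumption: the SMILES is read as (2S,3R,4aS,5S,8aR,5′R), i.e. H2/H4a/H5/H8a all cis and the C3 ester trans to the C2 methyl; Boc‑L‑Ala‑N(OMe)Me, 1‑chlorocyclopentene, (R)‑epichlorohydrin and the Grignard solutions are bought.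

## Route

Step 1
Reactants: 1 1-chlorocyclopent-1-ene; 2 oxirane
Product: 4 2-(cyclopent-1-en-1-yl)ethan-1-ol, via cyclopent-1-en-1-yllithium 3 (not isolated)
Conditions: Li (2.2 equiv, 1 % Na), Et2O, reflux; then 2, 0 °C → rt; H2O
Reagents that add atoms: none
Why: Reductive lithiation of the vinyl chloride gives the vinyllithium, which opens ethylene oxide (SN2 epoxide opening) to the homoallylic alcohol.

Step 2
Reactants: 4 2-(cyclopent-1-en-1-yl)ethan-1-ol
Product: 5 1-(2-bromoethyl)cyclopent-1-ene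
Conditions: CBr4, PPh3, CH2Cl2, 0 °C
Reagents that add atoms: carbon tetrabromide, BrC(Br)(Br)Br
Why: Appel bromination converts the primary alcohol into the bromide under neutral conditions that leave the trisubstituted alkene in place.

Step 3
Reactants: 5 1-(2-bromoethyl)cyclopent-1-ene; 6 tert-butyl N-[(2S)-1-[methoxy(methyl)amino]-1-oxopropan-2-yl]carbamate
Product: 8 tert-butyl N-[(2S)-5-(cyclopent-1-en-1-yl)-3-oxopentan-2-yl]carbamate, via 2-(cyclopent-1-en-1-yl)ethylmagnesium bromide 7 (not isolated)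
Conditions: 5, Mg, THF, rt; 6, i-PrMgCl (1.0 equiv), THF, −15 °C, then 7 (1.5 equiv), −15 °C → rt; aq. NH4Cl
Reagents that add atoms: none
Why: Weinreb ketone synthesis, in which the N‑magnesiated carbamate and the stable chelated tetrahedral intermediate prevent over‑addition and α‑epimerisation, so the alanine stereocentre (C2 of the target) is carried through unchanged.

Step 4
Reactants: 8 tert-butyl N-[(2S)-5-(cyclopent-1-en-1-yl)-3-oxopentan-2-yl]carbamate
Product: 9 tert-butyl N-[(2S,3R)-5-(cyclopent-1-en-1-yl)-3-hydroxypentan-2-yl]carbamate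
Conditions: LiAlH(O-t-Bu)3 (2.5 equiv), EtOH, −78 °C
Reagents that add atoms: none
Why: Chelation‑controlled (Cram‑cyclic) hydride reduction of an N–H carbamate α‑amino ketone gives the anti amino alcohol, setting C3 of the target as R.

Step 5
Reactants: 9 tert-butyl N-[(2S,3R)-5-(cyclopent-1-en-1-yl)-3-hydroxypentan-2-yl]carbamate
Product: 10 tert-butyl N-[(2S,3R)-3-(benzyloxy)-5-(cyclopent-1-en-1-yl)pentan-2-yl]carbamate
Conditions: BnOC(=NH)CCl3 (1.5 equiv), TfOH (5 mol %), CH2Cl2/cyclohexane 1:2, 0 °C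
Reagents that add atoms: benzyl 2,2,2-trichloroacetimidate, ClC(Cl)(Cl)C(=N)OCc1ccccc1
Why: Acid‑catalysed O‑benzylation with the trichloroacetimidate avoids the alkoxide that would close an oxazolidinone onto the Boc group under Williamson conditions.

Step 6
Reactants: 10 tert-butyl N-[(2S,3R)-3-(benzyloxy)-5-(cyclopent-1-en-1-yl)pentan-2-yl]carbamate
Product: 11 tert-butyl N-[(2S,3R)-3-(benzyloxy)-6,10-dioxodecan-2-yl]carbamate
Conditions: O3, CH2Cl2/MeOH 4:1, −78 °C (Sudan III end point); then Me2S, −78 °C → rt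
Reagents that add atoms: ozone, [O-][O+]=O
Why: Ozonolysis with reductive work‑up cleaves the electron‑rich ring alkene (much faster than the benzyl ether is attacked) and unmasks the 1,5‑keto aldehyde.

Step 7
Reactants: 11 tert-butyl N-[(2S,3R)-3-(benzyloxy)-6,10-dioxodecan-2-yl]carbamate
Product: 13 tert-butyl N-[(2S,3R)-3-(benzyloxy)-4-(6-oxocyclohex-1-en-1-yl)butan-2-yl]carbamate, via β-hydroxy ketone 12 (not isolated)
Conditions: piperidine (20 mol %), AcOH (20 mol %), toluene, 60 °C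
Reagents that add atoms: none
Why: Intramolecular aldol condensation, in which only attack of the chain‑bearing ketone α‑CH2 on the aldehyde can give a six‑membered ring, so the 2‑substituted cyclohex‑2‑enone forms regioselectively after dehydration.

Step 8
Reactants: 13 tert-butyl N-[(2S,3R)-3-(benzyloxy)-4-(6-oxocyclohex-1-en-1-yl)butan-2-yl]carbamate
Product: 15 (2S,3R,4aS,8aR)-3-(benzyloxy)-2-methyloctahydroquinolin-5(1H)-one, via amino enone 14 (not isolated)
Conditions: TFA/CH2Cl2 1:4, 0 °C → rt; evaporate; NaHCO3, MeOH/H2O 9:1, rt, 16 h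
Reagents that add atoms: none
Why: Boc removal frees the primary amine, which closes the piperidine by a reversible 6‑endo‑trig intramolecular aza‑Michael addition through a chair with methyl and benzyloxy equatorial, so C8a–H ends up cis to C2–H (8aR) while the enolisable C4a is obtained as an equilibrium mixture (trans‑fused 15 expected to dominate).

Step 9
Reactants: 15 (2S,3R,4aS,8aR)-3-(benzyloxy)-2-methyloctahydroquinolin-5(1H)-one
Product: 17 tert-butyl (2S,3R,4aR,8aR)-3-(benzyloxy)-2-methyl-5-oxooctahydroquinoline-1(2H)-carboxylate, via cis-fused amino ketone 16 (not isolated)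
Conditions: Boc2O (3 equiv), Et3N, THF, 60 °C; then DBU (0.2 equiv), rt
Reagents that add atoms: di-tert-butyl dicarbonate, CC(C)(C)OC(=O)OC(=O)OC(C)(C)C
Why: Carbamate formation on the ring nitrogen, after which A(1,3) strain of the N‑Boc group forces the C2 and C8a substituents axial, an arrangement only the cis ring fusion can adopt, so C4a equilibrates by enolisation to the cis‑fused (4aR) ketone.

Step 10
Reactants: 18 (2R)-2-(chloromethyl)oxirane; 19 ethylmagnesium bromide
Product: 20 (2R)-1-chloropentan-2-ol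
Conditions: CuI (10 mol %), THF, −50 → −20 °C; aq. NH4Cl
Reagents that add atoms: none
Why: Copper‑catalysed Grignard opening of the epoxide at its CH2 terminus (SN2) leaves the stereocentre untouched.

Step 11
Reactants: 20 (2R)-1-chloropentan-2-ol
Product: 21 (2R)-2-propyloxirane
Conditions: NaOH (50 % aq.), 0 °C → rt; distil
Reagents that add atoms: none
Why: Intramolecular Williamson etherification (SN2 at the CH2Cl carbon) closes the epoxide without touching the stereocentre.

Step 12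
Reactants: 21 (2R)-2-propyloxirane; 22 allylmagnesium bromide
Product: 23 (4R)-oct-7-en-4-ol
Conditions: CuI (10 mol %), THF, −30 → 0 °C; aq. NH4Cl
Reagents that add atoms: none
Why: Copper‑catalysed SN2 opening of the terminal epoxide at CH2 completes the C8 chain with the carbinol centre (the future C5′, R) preserved.

Step 13
Reactants: 23 (4R)-oct-7-en-4-ol
Product: 24 tert-butyldimethyl{[(4R)-oct-7-en-4-yl]oxy}silane
Conditions: TBSCl, imidazole, DMF, rt
Reagents that add atoms: tert-butyldimethylsilyl chloride, CC(C)(C)[Si](C)(C)Cl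
Why: Silylation protects the secondary alcohol as a TBS ether that survives ylide, hydrogenation and acylation conditions.

Step 14
Reactants: 24 tert-butyldimethyl{[(4R)-oct-7-en-4-yl]oxy}silane
Product: 26 (5R)-5-[(tert-butyldimethylsilyl)oxy]octan-1-ol, via B-alkyl-9-BBN adduct 25 (not isolated)
Conditions: 9-BBN, THF, 0 °C → rt; then 3 M NaOH, 30 % H2O2, 0 °C → rt
Reagents that add atoms: hydrogen peroxide, OO
Why: Anti‑Markovnikov hydroboration–oxidation of the terminal alkene with 9‑BBN gives the primary alcohol.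

Step 15
Reactants: 26 (5R)-5-[(tert-butyldimethylsilyl)oxy]octan-1-ol
Product: 27 tert-butyl{[(4R)-8-iodooctan-4-yl]oxy}dimethylsilane
Conditions: I2, PPh3, imidazole, CH2Cl2, 0 °C → rt
Reagents that add atoms: iodine, II
Why: Appel‑type iodination of the primary alcohol proceeds under conditions that keep the silyl ether.

Step 16
Reactants: 27 tert-butyl{[(4R)-8-iodooctan-4-yl]oxy}dimethylsilane
Product: 28 {(5R)-5-[(tert-butyldimethylsilyl)oxy]octyl}triphenylphosphonium iodide
Conditions: PPh3 (1.5 equiv), K2CO3 (cat.), MeCN, reflux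
Reagents that add atoms: triphenylphosphine, c1ccc(cc1)P(c1ccccc1)c1ccccc1
Why: SN2 quaternisation of triphenylphosphine by the primary iodide gives the Wittig salt.

Step 17
Reactants: 28 {(5R)-5-[(tert-butyldimethylsilyl)oxy]octyl}triphenylphosphonium iodide; 17 tert-butyl (2S,3R,4aR,8aR)-3-(benzyloxy)-2-methyl-5-oxooctahydroquinoline-1(2H)-carboxylate
Product: 30 tert-butyl (2S,3R,4aS,8aR)-3-(benzyloxy)-5-{(5R)-5-[(tert-butyldimethylsilyl)oxy]octylidene}-2-methyloctahydroquinoline-1(2H)-carboxylate (E/Z mixture), via phosphonium ylide 29 (not isolated)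
Conditions: 28 (3 equiv), KHMDS, THF, −78 → 0 °C; then 17, 0 → 50 °C
Reagents that add atoms: none
Why: Wittig olefination with the non‑stabilised ylide joins the two main fragments; the alkene geometry is irrelevant and C4a is already in its thermodynamically preferred cis‑fused configuration, so enolisation cannot erode it.

Step 18
Reactants: 30 tert-butyl (2S,3R,4aS,8aR)-3-(benzyloxy)-5-{(5R)-5-[(tert-butyldimethylsilyl)oxy]octylidene}-2-methyloctahydroquinoline-1(2H)-carboxylate
Product: 31 tert-butyl (2S,3R,4aS,5S,8aR)-5-{(5R)-5-[(tert-butyldimethylsilyl)oxy]octyl}-3-hydroxy-2-methyloctahydroquinoline-1(2H)-carboxylate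
Conditions: H2 (3 atm), 20 % Pd(OH)2/C, EtOAc, rt
Reagents that add atoms: none
Why: Heterogeneous hydrogenation delivers H2 to the exocyclic alkene from the convex face of the cis‑fused bicycle (the face of H4a and H8a, opposite the axial C4 methylene), setting C5 as S with all ring‑fusion hydrogens cis, and the same conditions hydrogenolyse the benzyl ether.

Step 19
Reactants: 32 (2E)-hex-2-enal; 33 malonic acid
Product: 35 (2E,4E)-octa-2,4-dienoic acid, via hex-2-enylidenemalonic acid 34 (not isolated)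
Conditions: pyridine, piperidine (cat.), 90 °C; then aq. HCl
Reagents that add atoms: none
Why: Knoevenagel–Doebner condensation with in situ decarboxylation gives the thermodynamically favoured (2E,4E)‑dienoic acid.

Step 20
Reactants: 31 tert-butyl (2S,3R,4aS,5S,8aR)-5-{(5R)-5-[(tert-butyldimethylsilyl)oxy]octyl}-3-hydroxy-2-methyloctahydroquinoline-1(2H)-carboxylate; 35 (2E,4E)-octa-2,4-dienoic acid
Product: 36 tert-butyl (2S,3R,4aS,5S,8aR)-5-{(5R)-5-[(tert-butyldimethylsilyl)oxy]octyl}-2-methyl-3-{[(2E,4E)-octa-2,4-dienoyl]oxy}octahydroquinoline-1(2H)-carboxylate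
Conditions: DCC, DMAP, CH2Cl2, 0 °C → rt
Reagents that add atoms: none
Why: Steglich esterification acylates the only free hydroxyl (C3–OH) with retention at C3, while the carbamate keeps the ring nitrogen from being acylated.

Step 21
Reactants: 36 tert-butyl (2S,3R,4aS,5S,8aR)-5-{(5R)-5-[(tert-butyldimethylsilyl)oxy]octyl}-2-methyl-3-{[(2E,4E)-octa-2,4-dienoyl]oxy}octahydroquinoline-1(2H)-carboxylate
Product: 37 lepadin H
Conditions: TFA/H2O 9:1, 0 °C → rt; then sat. aq. NaHCO3
Reagents that add atoms: none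
Why: Acidolysis removes the Boc group (tert‑butyl cation fragmentation) and hydrolyses the silyl ether in one operation without touching the dienoate or any stereocentre, and the protonated amine cannot take part in O→N acyl migration.

## Compound list

1 | 1-chlorocyclopent-1-ene | ClC1=CCCC1 | starting material
2 | oxirane (ethylene oxide) | C1CO1 | starting material
3 | cyclopent-1-en-1-yllithium | [Li]C1=CCCC1 | intermediate
4 | 2-(cyclopent-1-en-1-yl)ethan-1-ol | OCCC1=CCCC1 | intermediate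
5 | 1-(2-bromoethyl)cyclopent-1-ene | BrCCC1=CCCC1 | intermediate
6 | tert-butyl N-[(2S)-1-[methoxy(methyl)amino]-1-oxopropan-2-yl]carbamate (Boc-L-Ala Weinreb amide) | C[C@H](NC(=O)OC(C)(C)C)C(=O)N(C)OC | starting material
7 | [2-(cyclopent-1-en-1-yl)ethyl]magnesium bromide | Br[Mg]CCC1=CCCC1 | intermediate
8 | tert-butyl N-[(2S)-5-(cyclopent-1-en-1-yl)-3-oxopentan-2-yl]carbamate | C[C@H](NC(=O)OC(C)(C)C)C(=O)CCC1=CCCC1 | intermediate
9 | tert-butyl N-[(2S,3R)-5-(cyclopent-1-en-1-yl)-3-hydroxypentan-2-yl]carbamate | C[C@H](NC(=O)OC(C)(C)C)[C@H](O)CCC1=CCCC1 | intermediate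
10 | tert-butyl N-[(2S,3R)-3-(benzyloxy)-5-(cyclopent-1-en-1-yl)pentan-2-yl]carbamate | C[C@H](NC(=O)OC(C)(C)C)[C@H](OCc1ccccc1)CCC1=CCCC1 | intermediate
11 | tert-butyl N-[(2S,3R)-3-(benzyloxy)-6,10-dioxodecan-2-yl]carbamate | C[C@H](NC(=O)OC(C)(C)C)[C@H](OCc1ccccc1)CCC(=O)CCCC=O | intermediate
12 | tert-butyl N-[(2S,3R)-3-(benzyloxy)-4-(2-hydroxy-6-oxocyclohexyl)butan-2-yl]carbamate (ring diastereomers) | C[C@H](NC(=O)OC(C)(C)C)[C@H](OCc1ccccc1)CC1C(O)CCCC1=O | intermediate
13 | tert-butyl N-[(2S,3R)-3-(benzyloxy)-4-(6-oxocyclohex-1-en-1-yl)butan-2-yl]carbamate | C[C@H](NC(=O)OC(C)(C)C)[C@H](OCc1ccccc1)CC1=CCCCC1=O | intermediate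
14 | 2-[(2R,3S)-3-amino-2-(benzyloxy)butyl]cyclohex-2-en-1-one | C[C@H](N)[C@H](OCc1ccccc1)CC1=CCCCC1=O | intermediate
15 | (2S,3R,4aS,8aR)-3-(benzyloxy)-2-methyloctahydroquinolin-5(1H)-one (trans-fused; equilibrates with 16) | C(c1ccccc1)O[C@@H]2C[C@@H]3C(=O)CCC[C@H]3N[C@H]2C | intermediate
16 | (2S,3R,4aR,8aR)-3-(benzyloxy)-2-methyloctahydroquinolin-5(1H)-one (cis-fused) | C(c1ccccc1)O[C@@H]2C[C@H]3C(=O)CCC[C@H]3N[C@H]2C | intermediate
17 | tert-butyl (2S,3R,4aR,8aR)-3-(benzyloxy)-2-methyl-5-oxooctahydroquinoline-1(2H)-carboxylate (cis-fused) | C(c1ccccc1)O[C@@H]2C[C@H]3C(=O)CCC[C@H]3N(C(=O)OC(C)(C)C)[C@H]2C | intermediate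
18 | (2R)-2-(chloromethyl)oxirane ((R)-epichlorohydrin) | ClC[C@H]1CO1 | starting material
19 | ethylmagnesium bromide | CC[Mg]Br | starting material
20 | (2R)-1-chloropentan-2-ol | ClC[C@H](O)CCC | intermediate
21 | (2R)-2-propyloxirane | CCC[C@@H]1CO1 | intermediate
22 | allylmagnesium bromide | C=CC[Mg]Br | starting material
23 | (4R)-oct-7-en-4-ol | C=CCC[C@H](O)CCC | intermediate
24 | tert-butyldimethyl{[(4R)-oct-7-en-4-yl]oxy}silane | C=CCC[C@H](O[Si](C)(C)C(C)(C)C)CCC | intermediate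
25 | 9-{(5R)-5-[(tert-butyldimethylsilyl)oxy]octyl}-9-borabicyclo[3.3.1]nonane | B1(CCCC[C@H](O[Si](C)(C)C(C)(C)C)CCC)C2CCCC1CCC2 | intermediate
26 | (5R)-5-[(tert-butyldimethylsilyl)oxy]octan-1-ol | OCCCC[C@H](O[Si](C)(C)C(C)(C)C)CCC | intermediate
27 | tert-butyl{[(4R)-8-iodooctan-4-yl]oxy}dimethylsilane | ICCCC[C@H](O[Si](C)(C)C(C)(C)C)CCC | intermediate
28 | {(5R)-5-[(tert-butyldimethylsilyl)oxy]octyl}triphenylphosphonium iodide | [I-].c1ccccc1[P+](c1ccccc1)(c1ccccc1)CCCC[C@H](O[Si](C)(C)C(C)(C)C)CCC | intermediate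
29 | {(5R)-5-[(tert-butyldimethylsilyl)oxy]octylidene}triphenyl-λ5-phosphane | c1ccccc1P(c1ccccc1)(c1ccccc1)=CCCC[C@H](O[Si](C)(C)C(C)(C)C)CCC | intermediate
30 | tert-butyl (2S,3R,4aS,8aR)-3-(benzyloxy)-5-{(5R)-5-[(tert-butyldimethylsilyl)oxy]octylidene}-2-methyloctahydroquinoline-1(2H)-carboxylate (E/Z mixture; C4a is S by CIP priority change only, no inversion) | C(c1ccccc1)O[C@@H]2C[C@H]3C(=CCCC[C@H](O[Si](C)(C)C(C)(C)C)CCC)CCC[C@H]3N(C(=O)OC(C)(C)C)[C@H]2C | intermediate
31 | tert-butyl (2S,3R,4aS,5S,8aR)-5-{(5R)-5-[(tert-butyldimethylsilyl)oxy]octyl}-3-hydroxy-2-methyloctahydroquinoline-1(2H)-carboxylate | O[C@@H]1C[C@H]2[C@@H](CCCC[C@H](O[Si](C)(C)C(C)(C)C)CCC)CCC[C@H]2N(C(=O)OC(C)(C)C)[C@H]1C | intermediate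
32 | (2E)-hex-2-enal | CCC/C=C/C=O | starting material
33 | malonic acid | OC(=O)CC(=O)O | starting material
34 | 2-[(2E)-hex-2-en-1-ylidene]propanedioic acid | CCC/C=C/C=C(C(=O)O)C(=O)O | intermediate
35 | (2E,4E)-octa-2,4-dienoic acid | CCC/C=C/C=C/C(=O)O | intermediate
36 | tert-butyl (2S,3R,4aS,5S,8aR)-5-{(5R)-5-[(tert-butyldimethylsilyl)oxy]octyl}-2-methyl-3-{[(2E,4E)-octa-2,4-dienoyl]oxy}octahydroquinoline-1(2H)-carboxylate | CCC/C=C/C=C/C(=O)O[C@@H]1C[C@H]2[C@@H](CCCC[C@H](O[Si](C)(C)C(C)(C)C)CCC)CCC[C@H]2N(C(=O)OC(C)(C)C)[C@H]1C | intermediate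
37 | lepadin H, (2S,3R,4aS,5S,8aR)-5-[(5R)-5-hydroxyoctyl]-2-methyldecahydroquinolin-3-yl (2E,4E)-octa-2,4-dienoate | CCC/C=C/C=C/C(=O)O[C@@H]1C[C@H]2[C@@H](CCCC[C@H](O)CCC)CCC[C@H]2N[C@H]1C | target

## Step count and risks

Total step count: 21. Longest linear sequence: 13 steps (steps 1–9, 17, 18, 20, 21, from 1-chlorocyclopentene).

The three steps most likely to fail:

Step 8 (aza‑Michael ring closure). The freed primary amine may instead condense with the enone carbonyl (1,2‑addition to a conjugated bicyclic imine) or give an unsatisfactory C8a ratio. The fallback sets out from 11 and comes back at 17. The aldol is stopped at the β‑hydroxy ketone 12 (KOH cat., MeOH, 0 °C), which is oxidised (Dess–Martin periodinane) to the 1,3‑dione tert-butyl N-[(2S,3R)-3-(benzyloxy)-4-(2,6-dioxocyclohexyl)butan-2-yl]carbamate F1. TFA, then NaHCO3, removes the Boc group and the amine condenses with the dione to the bicyclic vinylogous amide (2S,3R)-3-(benzyloxy)-2-methyl-2,3,4,6,7,8-hexahydroquinolin-5(1H)-one F2. N‑Acylation (NaH, Boc2O, THF) gives tert-butyl (2S,3R)-3-(benzyloxy)-2-methyl-5-oxo-3,4,5,6,7,8-hexahydroquinoline-1(2H)-carboxylate F3. Its tetrasubstituted C4a=C8a bond is hydrogenated (H2, Pt/C, EtOAc) from the face opposite the pseudo‑axial C2 methyl, which puts H4a and H8a cis to H2 and gives 17 directly.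

Step 17 (Wittig olefination). The hindered, enolisable β‑carbamoyl ketone may be deprotonated by the basic ylide, giving no olefination or E1cB opening of the piperidine. The fallback sets out from 27 and 17 and comes back at 30. Iodine–lithium exchange on 27 (t‑BuLi, Et2O, −78 °C) gives {(5R)-5-[(tert-butyldimethylsilyl)oxy]octyl}lithium F4, which is transmetallated with anhydrous CeCl3 to the weakly basic dichloro{(5R)-5-[(tert-butyldimethylsilyl)oxy]octyl}cerium F5. This adds 1,2 to 17 to give the tertiary alcohol tert-butyl (2S,3R,4aR,8aR)-3-(benzyloxy)-5-{(5R)-5-[(tert-butyldimethylsilyl)oxy]octyl}-5-hydroxy-2-methyloctahydroquinoline-1(2H)-carboxylate F6 (C5 epimers). Burgess dehydration gives 30 together with its endocyclic isomer tert-butyl (2S,3R,4aS,8aR)-3-(benzyloxy)-5-{(5R)-5-[(tert-butyldimethylsilyl)oxy]octyl}-2-methyl-3,4,4a,7,8,8a-hexahydroquinoline-1(2H)-carboxylate F7, and both are reduced to 31 under the conditions of step 18.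

Step 18 (hydrogenation that sets C5). Facial selectivity may be eroded by double‑bond migration on palladium or by delivery from the concave face. The fallback sets out from 30 and comes back at 31. Radical hydrogen‑atom‑transfer hydrogenation (Mn(dpm)3 cat., PhSiH3, t‑BuOOH, i‑PrOH, rt) forms the C5 tertiary radical, which is quenched axially so that the side chain ends up equatorial (the thermodynamic 5S epimer). This gives tert-butyl (2S,3R,4aS,5S,8aR)-3-(benzyloxy)-5-{(5R)-5-[(tert-butyldimethylsilyl)oxy]octyl}-2-methyloctahydroquinoline-1(2H)-carboxylate F8, and hydrogenolysis of the benzyl ether (H2, Pd(OH)2/C, EtOAc) then gives 31.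

## Further compounds

F1 | step 8 | tert-butyl N-[(2S,3R)-3-(benzyloxy)-4-(2,6-dioxocyclohexyl)butan-2-yl]carbamate | C[C@H](NC(=O)OC(C)(C)C)[C@H](OCc1ccccc1)CC1C(=O)CCCC1=O
F2 | step 8 | (2S,3R)-3-(benzyloxy)-2-methyl-2,3,4,6,7,8-hexahydroquinolin-5(1H)-one | C(c1ccccc1)O[C@@H]2CC3=C(CCCC3=O)N[C@H]2C
F3 | step 8 | tert-butyl (2S,3R)-3-(benzyloxy)-2-methyl-5-oxo-3,4,5,6,7,8-hexahydroquinoline-1(2H)-carboxylate | C(c1ccccc1)O[C@@H]2CC3=C(CCCC3=O)N(C(=O)OC(C)(C)C)[C@H]2C
F4 | step 17 | {(5R)-5-[(tert-butyldimethylsilyl)oxy]octyl}lithium | [Li]CCCC[C@H](O[Si](C)(C)C(C)(C)C)CCC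
F5 | step 17 | dichloro{(5R)-5-[(tert-butyldimethylsilyl)oxy]octyl}cerium | Cl[Ce](Cl)CCCC[C@H](O[Si](C)(C)C(C)(C)C)CCC
F6 | step 17 | tert-butyl (2S,3R,4aR,8aR)-3-(benzyloxy)-5-{(5R)-5-[(tert-butyldimethylsilyl)oxy]octyl}-5-hydroxy-2-methyloctahydroquinoline-1(2H)-carboxylate (C5 epimers) | C(c1ccccc1)O[C@@H]2C[C@H]3C(O)(CCCC[C@H](O[Si](C)(C)C(C)(C)C)CCC)CCC[C@H]3N(C(=O)OC(C)(C)C)[C@H]2C
F7 | step 17 | tert-butyl (2S,3R,4aS,8aR)-3-(benzyloxy)-5-{(5R)-5-[(tert-butyldimethylsilyl)oxy]octyl}-2-methyl-3,4,4a,7,8,8a-hexahydroquinoline-1(2H)-carboxylate | C(c1ccccc1)O[C@@H]2C[C@H]3C(CCCC[C@H](O[Si](C)(C)C(C)(C)C)CCC)=CCC[C@H]3N(C(=O)OC(C)(C)C)[C@H]2C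
F8 | step 18 | tert-butyl (2S,3R,4aS,5S,8aR)-3-(benzyloxy)-5-{(5R)-5-[(tert-butyldimethylsilyl)oxy]octyl}-2-methyloctahydroquinoline-1(2H)-carboxylate | C(c1ccccc1)O[C@@H]2C[C@H]3[C@@H](CCCC[C@H](O[Si](C)(C)C(C)(C)C)CCC)CCC[C@H]3N(C(=O)OC(C)(C)C)[C@H]2C
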